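**Retrosynthetic overview**

- Feature: the pyran oxygen O1 and the pyran carbon C4 are attached to the neighbouring benzene carbons C8a and C4a, and this pair lies between C8–O and C5–O. The benzene ring therefore maps onto a symmetric 3,6-dimethoxybenzyne whose two triple-bond carbons accept one oxygen and one carbon.
- Key disconnection: C8a–O1 and C4–C4a together, giving silylaryl triflate 8 and (S)-β-hydroxy aldehyde 12 (alkoxide adds to the aryne, the aryl anion is captured by the aldehyde). C2 is set beforehand by Sharpless epoxidation of geraniol and no later step breaks a bond to it.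
- Further disconnections: C6–C(=O) (bromine–lithium exchange on 17, Weinreb enamide 20), the side-chain tertiary alcohol (Mukaiyama hydration), C3=C4 (dehydration of the C4 carbinol), the hydroquinone (oxidative demethylation, then dithionite).
- Ring order: the benzene ring is bought as 2,5-dimethoxyphenol, the pyran ring is closed in step 7, and the phenol ring of the cinnamoyl unit is bought.

Key step: step 7

Remark: the C2 carbinol configuration is taken from Sharpless epoxidation of geraniol, not from commercial linalool, whose optical purity varies; C4 of 14–16 is expected as both epimers and is removed in step 10, so it is left unassigned.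

**Route**

Step 1
Reactants: 1 2,5-dimethoxyphenol
Product: 2 2,5-dimethoxyphenyl N-isopropylcarbamate
Conditions: i-PrNCO (1.2 equiv), Et3N (0.2 equiv), CH2Cl2, rt
Reagents that add atoms: isopropyl isocyanate, CC(C)N=C=O
Why: Amine-catalysed addition of the phenol O–H to the isocyanate (carbamoylation) installs a directing group that can later be removed under mild base.

Step 2
Reactants: 2 2,5-dimethoxyphenyl N-isopropylcarbamate
Product: 6 3,6-dimethoxy-2-(trimethylsilyl)phenyl N-isopropylcarbamate, via N-silyl carbamate 3 (not isolated), via aryllithium 4 (not isolated), via N,C-disilyl carbamate 5 (not isolated)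
Conditions: TBSOTf, TMEDA, Et2O, 0 °C → rt; n-BuLi, TMEDA, −78 °C; TMSCl, −78 °C → rt; aq. NaHSO4
Reagents that add atoms: chlorotrimethylsilane, C[Si](C)(C)Cl
Why: Directed ortho-metalation: after transient N-silylation the carbamate directs lithiation to C6–H, the only free position ortho to it and also ortho to a methoxy group, and the silyl chloride quench is followed by hydrolysis of the N–Si bond on work-up.

Step 3
Reactants: 6 3,6-dimethoxy-2-(trimethylsilyl)phenyl N-isopropylcarbamate
Product: 8 3,6-dimethoxy-2-(trimethylsilyl)phenyl trifluoromethanesulfonate, via silylphenol 7 (not isolated)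
Conditions: DBU, Et2NH, MeCN, 40 °C; then PhNTf2, rt
Reagents that add atoms: N-phenylbis(trifluoromethanesulfonimide), O=S(=O)(N(c1ccccc1)S(=O)(=O)C(F)(F)F)C(F)(F)F
Why: Base-induced E1cB loss of isopropyl isocyanate (trapped by Et2NH as a urea) frees the phenoxide, which is sulfonylated in the same flask without disturbing the aryl–silicon bond.

Step 4
Reactants: 9 geraniol
Product: 10 (2S,3S)-2,3-epoxygeraniol
Conditions: Ti(OiPr)4 (5 mol%), L-(+)-diethyl tartrate (7 mol%), t-BuOOH, 4 Å MS, CH2Cl2, −20 °C
Reagents that add atoms: tert-butyl hydroperoxide, CC(C)(C)OO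
Why: Sharpless asymmetric epoxidation oxidises only the allylic alcohol alkene, and L-(+)-diethyl tartrate should set the (2S,3S) configuration, C3 of which becomes C2 of the target.

Step 5
Reactants: 10 (2S,3S)-2,3-epoxygeraniol
Product: 11 (3S)-3,7-dimethyloct-6-ene-1,3-diol
Conditions: NaAlH2(OCH2CH2OMe)2 (Red-Al), THF, 0 °C → rt; aq. potassium sodium tartrate
Reagents that add atoms: none
Why: Hydroxyl-directed reductive opening of a 2,3-epoxy alcohol: the alkoxyaluminium hydride delivers hydride to C2, so the C3–O bond and its configuration are kept and the 1,3-diol should form.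

Step 6
Reactants: 11 (3S)-3,7-dimethyloct-6-ene-1,3-diol
Product: 12 (3S)-3-hydroxy-3,7-dimethyloct-6-enal
Conditions: TEMPO (10 mol%), PhI(OAc)2 (1.1 equiv), CH2Cl2, rt
Reagents that add atoms: none
Why: Oxoammonium (TEMPO) oxidation is selective for the primary alcohol, cannot oxidise the tertiary one and stops at the aldehyde under anhydrous conditions; the β-hydroxy aldehyde is used at once because it can lose water.

Step 7
Reactants: 8 3,6-dimethoxy-2-(trimethylsilyl)phenyl trifluoromethanesulfonate; 12 (3S)-3-hydroxy-3,7-dimethyloct-6-enal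
Product: 14 (2S)-5,8-dimethoxy-2-methyl-2-(4-methylpent-3-en-1-yl)chroman-4-ol (both C4 epimers), via 3,6-dimethoxybenzyne 13 (not isolated)
Conditions: CsF (3 equiv), 18-crown-6 (0.5 equiv), 4 Å MS, THF, 0 °C → rt; 12 (1.5 equiv), 8 added over 1 h; aq. NH4Cl
Reagents that add atoms: none
Why: Proposed new method: fluoride removes the silyl group and triflate from 8 to release aryne 13; the tertiary alkoxide of 12 (formed in low concentration by fluoride and regenerated when the product alkoxide takes a proton from further 12) adds to the triple bond to make C8a–O1, and the aryl anion, inductively stabilised by the adjacent methoxy group and held six atoms from the aldehyde, adds to C=O to make C4–C4a. The closest known reactions are the fluoride-mediated annulations of arynes with salicylaldehydes and 2-hydroxyaryl ketones to xanthenols and the insertion of arynes into alcohol O–H bonds; an aliphatic β-hydroxy aldehyde has not been used in this way. The pyran ring closes by 6-exo-trig attack of the aryl carbanion on the aldehyde. C4 is formed without control, which is harmless because it is dehydrated in step 10, while C2 keeps its configuration because its C–O bond is never broken. The step needs carbonyl capture to outrun protonation of the aryl anion and retro-aldol cleavage of the alkoxide: the aprotic solvent, the intramolecular six-membered transition state and the excess of 12 over the aryne serve the first, and the low stationary alkoxide concentration serves the second. Regiochemistry does not arise because the two aryne carbons of 13 are equivalent.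

Step 8
Reactants: 14 (2S)-5,8-dimethoxy-2-methyl-2-(4-methylpent-3-en-1-yl)chroman-4-ol
Product: 15 (2S)-2-(4-hydroxy-4-methylpentyl)-5,8-dimethoxy-2-methylchroman-4-ol
Conditions: Co(acac)2 (20 mol%), PhSiH3 (2 equiv), O2 (1 atm), THF, rt; aq. Na2S2O3
Reagents that add atoms: dioxygen, O=O
Why: Mukaiyama hydration (hydrogen-atom transfer from a cobalt hydride, then O2 trapping of the tertiary radical) should give the Markovnikov tertiary alcohol; the side-chain alkene is the only alkene present, which is why hydration precedes formation of the chromene double bond.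

Step 9
Reactants: 15 (2S)-2-(4-hydroxy-4-methylpentyl)-5,8-dimethoxy-2-methylchroman-4-ol
Product: 16 (2S)-6-bromo-2-(4-hydroxy-4-methylpentyl)-5,8-dimethoxy-2-methylchroman-4-ol
Conditions: NBS (1.05 equiv), NaHCO3, MeCN, 0 °C, dark
Reagents that add atoms: N-bromosuccinimide, O=C1CCC(=O)N1Br
Why: Electrophilic aromatic bromination should go to C6, which is ortho to the C5 methoxy group and para to ring oxygen O1, whereas C7 has only one ortho oxygen donor; brominating now avoids competition from the later C3=C4 alkene.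

Step 10
Reactants: 16 (2S)-6-bromo-2-(4-hydroxy-4-methylpentyl)-5,8-dimethoxy-2-methylchroman-4-ol
Product: 17 5-[(2S)-6-bromo-5,8-dimethoxy-2-methyl-2H-chromen-2-yl]-2-methylpentan-2-ol
Conditions: PPTS (10 mol%), 1,2-dichloroethane (0.02 M), 60 °C
Reagents that add atoms: none
Why: Acid-catalysed E1 dehydration: the C4 cation is stabilised by the ortho C5 methoxy group and by O1, so the benzylic alcohol should ionise under conditions that leave the tertiary alkyl alcohol alone, and C2 is not involved.

Step 11
Reactants: 18 4-(tert-butyldimethylsilyloxy)benzaldehyde; 19 diethyl [2-(methoxy(methyl)amino)-2-oxoethyl]phosphonate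
Product: 20 (E)-3-[4-(tert-butyldimethylsilyloxy)phenyl]-N-methoxy-N-methylprop-2-enamide
Conditions: LiCl, DBU, MeCN, rt
Reagents that add atoms: none
Why: Horner–Wadsworth–Emmons olefination under Masamune–Roush conditions with a stabilised phosphonate should give the E-enamide, and the mild amine base spares the aryl silyl ether.

Step 12
Reactants: 17 5-[(2S)-6-bromo-5,8-dimethoxy-2-methyl-2H-chromen-2-yl]-2-methylpentan-2-ol; 20 (E)-3-[4-(tert-butyldimethylsilyloxy)phenyl]-N-methoxy-N-methylprop-2-enamide
Product: 23 (E)-3-[4-(tert-butyldimethylsilyloxy)phenyl]-1-[(2S)-2-(4-hydroxy-4-methylpentyl)-5,8-dimethoxy-2-methyl-2H-chromen-6-yl]prop-2-en-1-one, via dilithio aryl alkoxide 21 (not isolated), via tetrahedral adduct 22 (not isolated)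
Conditions: n-BuLi (2.1 equiv), THF, −78 °C; then 20 (1.2 equiv), −78 → −40 °C; cold aq. NH4Cl
Reagents that add atoms: none
Why: The first equivalent of n-BuLi forms the lithium alkoxide and the second effects bromine–lithium exchange at C6; the aryllithium adds 1,2 to the Weinreb amide and the chelated adduct releases the ketone only on work-up (Weinreb ketone synthesis), so over-addition is avoided.

Step 13
Reactants: 23 (E)-3-[4-(tert-butyldimethylsilyloxy)phenyl]-1-[(2S)-2-(4-hydroxy-4-methylpentyl)-5,8-dimethoxy-2-methyl-2H-chromen-6-yl]prop-2-en-1-one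
Product: 25 (E)-3-[4-(tert-butyldimethylsilyloxy)phenyl]-1-[(2S)-5,8-dihydroxy-2-(4-hydroxy-4-methylpentyl)-2-methyl-2H-chromen-6-yl]prop-2-en-1-one, via quinone 24 (not isolated)
Conditions: (NH4)2Ce(NO3)6 (2.5 equiv), MeCN–H2O, 0 °C; then aq. Na2S2O4, EtOAc, rt
Reagents that add atoms: water, O
Why: Oxidative demethylation of a para-dimethoxyarene by tetravalent cerium (water attacks C5 and C8 of the radical cation and methanol leaves) should give the para-quinone without involving O1, and dithionite reduces it at once to the hydroquinone.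

Step 14
Reactants: 25 (E)-3-[4-(tert-butyldimethylsilyloxy)phenyl]-1-[(2S)-5,8-dihydroxy-2-(4-hydroxy-4-methylpentyl)-2-methyl-2H-chromen-6-yl]prop-2-en-1-one
Product: 26 (E)-1-[(2S)-5,8-dihydroxy-2-(4-hydroxy-4-methylpentyl)-2-methyl-2H-chromen-6-yl]-3-(4-hydroxyphenyl)prop-2-en-1-one
Conditions: KHF2 (2 equiv), MeOH (degassed), rt, argon
Reagents that add atoms: none
Why: Fluoride-mediated desilylation with bifluoride cleaves the aryl silicon–oxygen bond under nearly neutral conditions that should leave the hydroquinone, the enone and the chromene intact.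

**Compound list**

1 | 2,5-dimethoxyphenol | COc1ccc(OC)c(O)c1 | starting material
2 | 2,5-dimethoxyphenyl N-isopropylcarbamate | COc1ccc(OC)c(OC(=O)NC(C)C)c1 | intermediate
3 | 2,5-dimethoxyphenyl N-(tert-butyldimethylsilyl)-N-isopropylcarbamate | COc1ccc(OC)c(OC(=O)N(C(C)C)[Si](C)(C)C(C)(C)C)c1 | intermediate (not isolated)
4 | 2-lithio-3,6-dimethoxyphenyl N-(tert-butyldimethylsilyl)-N-isopropylcarbamate | COc1ccc(OC)c(OC(=O)N(C(C)C)[Si](C)(C)C(C)(C)C)c1[Li] | intermediate (not isolated)
5 | 3,6-dimethoxy-2-(trimethylsilyl)phenyl N-(tert-butyldimethylsilyl)-N-isopropylcarbamate | COc1ccc(OC)c(OC(=O)N(C(C)C)[Si](C)(C)C(C)(C)C)c1[Si](C)(C)C | intermediate (not isolated)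
6 | 3,6-dimethoxy-2-(trimethylsilyl)phenyl N-isopropylcarbamate | COc1ccc(OC)c(OC(=O)NC(C)C)c1[Si](C)(C)C | intermediate
7 | 3,6-dimethoxy-2-(trimethylsilyl)phenol | COc1ccc(OC)c(O)c1[Si](C)(C)C | intermediate (not isolated)
8 | 3,6-dimethoxy-2-(trimethylsilyl)phenyl trifluoromethanesulfonate | COc1ccc(OC)c(OS(=O)(=O)C(F)(F)F)c1[Si](C)(C)C | intermediate
9 | geraniol, (E)-3,7-dimethylocta-2,6-dien-1-ol | CC(C)=CCC/C(C)=C/CO | starting material
10 | (2S,3S)-2,3-epoxygeraniol, [(2S,3S)-3-methyl-3-(4-methylpent-3-en-1-yl)oxiran-2-yl]methanol | CC(C)=CCC[C@]1(C)O[C@H]1CO | intermediate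
11 | (3S)-3,7-dimethyloct-6-ene-1,3-diol | OCC[C@@](C)(O)CCC=C(C)C | intermediate
12 | (3S)-3-hydroxy-3,7-dimethyloct-6-enal | O=CC[C@@](C)(O)CCC=C(C)C | intermediate
13 | 3,6-dimethoxybenzyne | COC1=CC=C(OC)C#C1 | intermediate (not isolated)
14 | (2S)-5,8-dimethoxy-2-methyl-2-(4-methylpent-3-en-1-yl)chroman-4-ol, both C4 epimers | CC(C)=CCC[C@@]1(C)CC(O)c2c(OC)ccc(OC)c2O1 | intermediate
15 | (2S)-2-(4-hydroxy-4-methylpentyl)-5,8-dimethoxy-2-methylchroman-4-ol, both C4 epimers | CC(C)(O)CCC[C@@]1(C)CC(O)c2c(OC)ccc(OC)c2O1 | intermediate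
16 | (2S)-6-bromo-2-(4-hydroxy-4-methylpentyl)-5,8-dimethoxy-2-methylchroman-4-ol, both C4 epimers | CC(C)(O)CCC[C@@]1(C)CC(O)c2c(OC)c(Br)cc(OC)c2O1 | intermediate
17 | 5-[(2S)-6-bromo-5,8-dimethoxy-2-methyl-2H-chromen-2-yl]-2-methylpentan-2-ol | CC(C)(O)CCC[C@@]1(C)C=Cc2c(OC)c(Br)cc(OC)c2O1 | intermediate
18 | 4-(tert-butyldimethylsilyloxy)benzaldehyde | O=Cc1ccc(O[Si](C)(C)C(C)(C)C)cc1 | starting material
19 | diethyl [2-(methoxy(methyl)amino)-2-oxoethyl]phosphonate | CCOP(=O)(CC(=O)N(C)OC)OCC | starting material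
20 | (E)-3-[4-(tert-butyldimethylsilyloxy)phenyl]-N-methoxy-N-methylprop-2-enamide | CON(C)C(=O)/C=C/c1ccc(O[Si](C)(C)C(C)(C)C)cc1 | intermediate
21 | lithium alkoxide of 17 lithiated at C6 in place of bromine | [Li]OC(C)(C)CCC[C@@]1(C)C=Cc2c(OC)c([Li])cc(OC)c2O1 | intermediate (not isolated)
22 | dilithium salt of the N-methoxy-N-methyl hemiaminal formed from 21 and 20 | [Li]OC(C)(C)CCC[C@@]1(C)C=Cc2c(OC)c(C(O[Li])(/C=C/c3ccc(O[Si](C)(C)C(C)(C)C)cc3)N(C)OC)cc(OC)c2O1 | intermediate (not isolated)
23 | (E)-3-[4-(tert-butyldimethylsilyloxy)phenyl]-1-[(2S)-2-(4-hydroxy-4-methylpentyl)-5,8-dimethoxy-2-methyl-2H-chromen-6-yl]prop-2-en-1-one | CC(C)(O)CCC[C@@]1(C)C=Cc2c(OC)c(C(=O)/C=C/c3ccc(O[Si](C)(C)C(C)(C)C)cc3)cc(OC)c2O1 | intermediate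
24 | (2S)-6-[(E)-3-(4-(tert-butyldimethylsilyloxy)phenyl)prop-2-enoyl]-2-(4-hydroxy-4-methylpentyl)-2-methyl-2H-chromene-5,8-dione | CC(C)(O)CCC[C@@]1(C)C=CC2=C(O1)C(=O)C=C(C(=O)/C=C/c3ccc(O[Si](C)(C)C(C)(C)C)cc3)C2=O | intermediate (not isolated)
25 | (E)-3-[4-(tert-butyldimethylsilyloxy)phenyl]-1-[(2S)-5,8-dihydroxy-2-(4-hydroxy-4-methylpentyl)-2-methyl-2H-chromen-6-yl]prop-2-en-1-one | CC(C)(O)CCC[C@@]1(C)C=Cc2c(O)c(C(=O)/C=C/c3ccc(O[Si](C)(C)C(C)(C)C)cc3)cc(O)c2O1 | intermediate
26 | (E)-1-[(2S)-5,8-dihydroxy-2-(4-hydroxy-4-methylpentyl)-2-methyl-2H-chromen-6-yl]-3-(4-hydroxyphenyl)prop-2-en-1-one | CC(C)(O)CCC[C@@]1(C)C=Cc2c(O)c(C(=O)/C=C/c3ccc(O)cc3)cc(O)c2O1 | target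

**Step count and risks**

Total steps: 14. Longest linear sequence: 10 steps (1, 2, 3, 7, 8, 9, 10, 12, 13, 14; the line from geraniol through steps 4, 5, 6 is equally long).

Step 7 (aryne annulation). Three processes may defeat it: protonation of the aryl anion before it reaches the aldehyde, which would stop at simple O-arylation; retro-aldol cleavage or loss of water from the hydroxy aldehyde under fluoride; and slow addition of the hindered tertiary alkoxide to a triple bond flanked by two methoxy groups. The fallback makes the same two bonds in the reverse order by established reactions, setting out from 12 and returning at 14. Commercial 2-bromo-1,4-dimethoxybenzene (COc1ccc(OC)c(Br)c1) is deprotonated between bromine and methoxy with LiN(iPr)2 in THF at −78 °C to give 2-bromo-3,6-dimethoxyphenyllithium F1. Two equivalents are added to 12 at −78 °C; the first removes the hydroxyl proton and the second adds to the aldehyde, giving (3S)-1-(2-bromo-3,6-dimethoxyphenyl)-3,7-dimethyloct-6-ene-1,3-diol F2 after NH4Cl work-up. Intramolecular Ullmann-type C–O coupling of the tertiary alcohol with the aryl bromide (CuI, 1,10-phenanthroline, Cs2CO3, toluene, 110 °C) should then close the pyran ring to 14. The C–O bond at the carbinol stereocentre is not broken, so the configuration is kept.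

Step 13 (oxidative demethylation). Water or nitrate may add to the very electrophilic acylquinone, and the oxidant may attack the chromene double bond or the silyloxystyryl unit. The fallback unmasks the hydroquinone before the cinnamoyl group is present and ends with a non-oxidative deprotection, setting out from 17 and returning at 25. Treatment of 17 with (NH4)2Ce(NO3)6 in MeCN–H2O gives (2S)-6-bromo-2-(4-hydroxy-4-methylpentyl)-2-methyl-2H-chromene-5,8-dione F3, reduced in the same operation by Na2S2O4 to (2S)-6-bromo-2-(4-hydroxy-4-methylpentyl)-2-methyl-2H-chromene-5,8-diol F4. MOMCl and i-Pr2NEt in CH2Cl2 convert it into 5-[(2S)-6-bromo-5,8-bis(methoxymethoxy)-2-methyl-2H-chromen-2-yl]-2-methylpentan-2-ol F5. n-BuLi (2.1 equiv, THF, −78 °C) gives the dilithio aryl alkoxide F6, which adds to 20 to give the tetrahedral adduct F7 and, after NH4Cl work-up, the bis(methoxymethyl) chalcone F8. Dilute HCl in MeOH at rt should cleave the two aryl acetals and leave the aryl silyl ether, giving 25, which continues with step 14.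

Step 12 (lithiation and acylation). Halogen–lithium exchange may be incomplete or the aryllithium may be quenched within the alkoxide aggregate, and the aryllithium or the liberated N,O-dimethylhydroxylamine may add in conjugate fashion to the enamide or enone. The fallback avoids organolithium chemistry and builds the enone by condensation, setting out from 17 and returning at 23. Stille coupling of 17 with tributyl(1-ethoxyvinyl)stannane (PdCl2(PPh3)2, toluene, 100 °C) gives 5-[(2S)-6-(1-ethoxyvinyl)-5,8-dimethoxy-2-methyl-2H-chromen-2-yl]-2-methylpentan-2-ol F9, hydrolysed by dilute aqueous HCl in THF to 1-[(2S)-2-(4-hydroxy-4-methylpentyl)-5,8-dimethoxy-2-methyl-2H-chromen-6-yl]ethan-1-one F10. Claisen–Schmidt condensation with 4-hydroxybenzaldehyde (KOH, EtOH, rt) gives (E)-1-[(2S)-2-(4-hydroxy-4-methylpentyl)-5,8-dimethoxy-2-methyl-2H-chromen-6-yl]-3-(4-hydroxyphenyl)prop-2-en-1-one F11. TBSCl and imidazole in DMF silylate the phenol only and return to 23.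

**Further compounds**

F1 | step 7 | 2-bromo-3,6-dimethoxyphenyllithium | COc1ccc(OC)c([Li])c1Br
F2 | step 7 | (3S)-1-(2-bromo-3,6-dimethoxyphenyl)-3,7-dimethyloct-6-ene-1,3-diol, both C1 epimers | COc1ccc(OC)c(C(O)C[C@@](C)(O)CCC=C(C)C)c1Br
F3 | step 13 | (2S)-6-bromo-2-(4-hydroxy-4-methylpentyl)-2-methyl-2H-chromene-5,8-dione | CC(C)(O)CCC[C@@]1(C)C=CC2=C(O1)C(=O)C=C(Br)C2=O
F4 | step 13 | (2S)-6-bromo-2-(4-hydroxy-4-methylpentyl)-2-methyl-2H-chromene-5,8-diol | CC(C)(O)CCC[C@@]1(C)C=Cc2c(O)c(Br)cc(O)c2O1
F5 | step 13 | 5-[(2S)-6-bromo-5,8-bis(methoxymethoxy)-2-methyl-2H-chromen-2-yl]-2-methylpentan-2-ol | CC(C)(O)CCC[C@@]1(C)C=Cc2c(OCOC)c(Br)cc(OCOC)c2O1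
F6 | step 13 | lithium alkoxide of F5 lithiated at C6 in place of bromine | [Li]OC(C)(C)CCC[C@@]1(C)C=Cc2c(OCOC)c([Li])cc(OCOC)c2O1
F7 | step 13 | dilithium salt of the N-methoxy-N-methyl hemiaminal formed from F6 and 20 | [Li]OC(C)(C)CCC[C@@]1(C)C=Cc2c(OCOC)c(C(O[Li])(/C=C/c3ccc(O[Si](C)(C)C(C)(C)C)cc3)N(C)OC)cc(OCOC)c2O1
F8 | step 13 | (E)-3-[4-(tert-butyldimethylsilyloxy)phenyl]-1-[(2S)-2-(4-hydroxy-4-methylpentyl)-5,8-bis(methoxymethoxy)-2-methyl-2H-chromen-6-yl]prop-2-en-1-one | CC(C)(O)CCC[C@@]1(C)C=Cc2c(OCOC)c(C(=O)/C=C/c3ccc(O[Si](C)(C)C(C)(C)C)cc3)cc(OCOC)c2O1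
F9 | step 12 | 5-[(2S)-6-(1-ethoxyvinyl)-5,8-dimethoxy-2-methyl-2H-chromen-2-yl]-2-methylpentan-2-ol | CC(C)(O)CCC[C@@]1(C)C=Cc2c(OC)c(C(=C)OCC)cc(OC)c2O1
F10 | step 12 | 1-[(2S)-2-(4-hydroxy-4-methylpentyl)-5,8-dimethoxy-2-methyl-2H-chromen-6-yl]ethan-1-one | CC(C)(O)CCC[C@@]1(C)C=Cc2c(OC)c(C(C)=O)cc(OC)c2O1
F11 | step 12 | (E)-1-[(2S)-2-(4-hydroxy-4-methylpentyl)-5,8-dimethoxy-2-methyl-2H-chromen-6-yl]-3-(4-hydroxyphenyl)prop-2-en-1-one | CC(C)(O)CCC[C@@]1(C)C=Cc2c(OC)c(C(=O)/C=C/c3ccc(O)cc3)cc(OC)c2O1
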